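**Plan**

1. Locants: coumarin O1, C2, C3, C4, C4a–C8a; side chain C1'–C12' counted from C3. The first cut is C3'(sp2)–C4'(sp3) inside the skipped 1,5-diene C2'=C3'–C4'–C5'–C6'=C7'. Because C4' is homoallylic to C6'=C7', it is the end of a 1,3-diene C4'=C5'–C6'=C7' that 9-BBN converts into a primary alkylborane; C3' is the methyl-bearing carbon of an (E)-alkenyl iodide that already carries the finished 4-hydroxycoumarin (benzene ring fused to the 4-hydroxy-2-pyranone ring).
2. Further cuts, diene half: C4'=C5' (Wittig), benzoate O–acyl, and C12'–O (allylic C–H hydroxylation of geranyl acetate). Coumarin half: C3–C4 of the pyranone ring (intramolecular Claisen), O1–C2 (ester), C3'–I (from the alkyne of hex-4-yn-1-ol).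
3. Forward: geranyl acetate → C12' hydroxylation → benzoate → free C5' alcohol → enal → triene (steps 1–5). Hex-4-yn-1-ol → (E)-iodoalkene → acid → salicylate ester → pyranone ring closed onto the preformed benzene ring (steps 6–9). The halves are joined last, with the benzoate and the free 4-OH already in place (step 10).
4. Stereochemistry: there are no stereocentres. C6'=C7' (E) comes with geranyl acetate, C10'=C11' (E) from the ene/[2,3] course of the SeO2 oxidation, and C2'=C3' (E) from syn hydrozirconation followed by a stereoretentive coupling.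

Key step: step 10

**Route**

Step 1
Reactants: 1 geranyl acetate
Product: 2 (2E,6E)-8-hydroxy-3,7-dimethylocta-2,6-dien-1-yl acetate
Conditions: SeO2 (0.3 equiv), t-BuOOH (70% aq., 3 equiv), salicylic acid (0.1 equiv), CH2Cl2, rt
Reagents that add atoms: selenium dioxide, O=[Se]=O (oxygen carrier); tert-butyl hydroperoxide, CC(C)(C)OO (terminal oxygen source)
Why: Catalytic SeO2 allylic oxidation (ene reaction, then [2,3]-sigmatropic shift of the allylseleninic acid) should attack the electron-richer distal alkene, since the allylic acetate deactivates the proximal one, and should hydroxylate the methyl group trans to the chain, which fixes the E geometry of the future C10'=C11' unit.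

Step 2
Reactants: 2 (2E,6E)-8-hydroxy-3,7-dimethylocta-2,6-dien-1-yl acetate
Product: 3 (2E,6E)-8-(acetyloxy)-2,6-dimethylocta-2,6-dien-1-yl benzoate
Conditions: BzCl (1.2 equiv), pyridine (3 equiv), DMAP (0.05 equiv), CH2Cl2, 0 °C → rt
Reagents that add atoms: benzoyl chloride, O=C(Cl)c1ccccc1
Why: DMAP-catalysed acylation of the only free hydroxyl group installs the benzoate of the target at the outset, where it also protects the C12' oxygen through the rest of the route.

Step 3
Reactants: 3 (2E,6E)-8-(acetyloxy)-2,6-dimethylocta-2,6-dien-1-yl benzoate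
Product: 4 (2E,6E)-8-hydroxy-2,6-dimethylocta-2,6-dien-1-yl benzoate
Conditions: Mg(OMe)2 (2 equiv), MeOH, rt, stopped when 3 is consumed
Reagents that add atoms: none
Why: Chemoselective transesterification: Mg(OMe)2 in methanol cleaves an acetate markedly faster than a benzoate, whose acyl carbon is conjugated and more hindered, so the primary allylic alcohol at the future C5' should be freed while the benzoate stays.

Step 4
Reactants: 4 (2E,6E)-8-hydroxy-2,6-dimethylocta-2,6-dien-1-yl benzoate
Product: 5 (2E,6E)-2,6-dimethyl-8-oxoocta-2,6-dien-1-yl benzoate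
Conditions: MnO2 (activated, 15 equiv), CH2Cl2, rt
Reagents that add atoms: none
Why: MnO2 allylic oxidation converts the primary allylic alcohol into the enal on the oxide surface without isomerising the trisubstituted alkene and without touching the benzoate.

Step 5
Reactants: 5 (2E,6E)-2,6-dimethyl-8-oxoocta-2,6-dien-1-yl benzoate
Product: 6 (2E,6E)-2,6-dimethylnona-2,6,8-trien-1-yl benzoate
Conditions: Ph3PCH3Br (1.2 equiv), NaN(SiMe3)2 (1.15 equiv), THF, 0 °C; then 5, −78 °C → 0 °C
Reagents that add atoms: methyltriphenylphosphonium bromide, C[P+](c1ccccc1)(c1ccccc1)c1ccccc1.[Br-] (as its ylide)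
Why: Wittig methylenation with the non-stabilised ylide reacts with the aldehyde far faster than with the benzoate at low temperature and turns the aldehyde carbon C5' into the diene terminus C5'=C4' without affecting the existing E alkenes.

Step 6
Reactants: 7 hex-4-yn-1-ol
Product: 9 (4E)-5-iodohex-4-en-1-ol, via alkenylzirconocene 8 (not isolated)
Conditions: Cp2Zr(H)Cl (3 equiv), THF, 50 °C; then I2 (2.2 equiv), 0 °C; aq. Na2S2O3
Reagents that add atoms: iodine, [I][I]
Why: Hydrozirconation–iodination: the syn addition of Zr–H, equilibrated by the excess of Cp2Zr(H)Cl, should place zirconium on the less hindered methyl-bearing alkyne carbon, and iodinolysis of the C–Zr bond with retention should give the alkenyl iodide with iodine trans to the chain.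

Step 7
Reactants: 9 (4E)-5-iodohex-4-en-1-ol
Product: 10 (4E)-5-iodohex-4-enoic acid
Conditions: TEMPO (0.2 equiv), PhI(OAc)2 (2.2 equiv), MeCN/H2O (1:1), rt
Reagents that add atoms: water, O
Why: The TEMPO/PhI(OAc)2 oxidation takes the primary alcohol through the aldehyde hydrate to the carboxylic acid under conditions that should leave the alkenyl iodide untouched.

Step 8
Reactants: 10 (4E)-5-iodohex-4-enoic acid; 11 methyl salicylate
Product: 12 methyl 2-{[(4E)-5-iodohex-4-enoyl]oxy}benzoate
Conditions: N,N'-dicyclohexylcarbodiimide (1.1 equiv), DMAP (0.1 equiv), CH2Cl2, 0 °C → rt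
Reagents that add atoms: none
Why: Steglich esterification (carbodiimide activation, DMAP acyl transfer) acylates the phenolic oxygen of methyl salicylate and so forms the O1–C2 bond and places the enolisable CH2 next to the methyl ester.

Step 9
Reactants: 12 methyl 2-{[(4E)-5-iodohex-4-enoyl]oxy}benzoate
Product: 13 4-hydroxy-3-[(2E)-3-iodobut-2-en-1-yl]-2H-chromen-2-one
Conditions: LiN(SiMe3)2 (2.5 equiv), THF, −78 °C → 0 °C; then 1 M HCl
Reagents that add atoms: none
Why: Intramolecular Claisen (Dieckmann-type) condensation: the lithium ester enolate should attack the neighbouring methyl ester in a 6-exo-trig closure that forms C3–C4, methoxide leaves, and deprotonation to the stabilised coumarin-4-olate drives the reaction while the E-alkenyl iodide remains a spectator at low temperature.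

Step 10
Reactants: 6 (2E,6E)-2,6-dimethylnona-2,6,8-trien-1-yl benzoate; 13 4-hydroxy-3-[(2E)-3-iodobut-2-en-1-yl]-2H-chromen-2-one
Product: 15 E-omega-benzoyloxyferulenol, via homoallylic 9-BBN borane 14 (not isolated)
Conditions: 6 (1.3 equiv), 9-BBN (0.5 M in THF, 1.35 equiv), 0 °C → rt; then 13 (1 equiv), Pd(dppf)Cl2 (5 mol %), AsPh3 (10 mol %), Cs2CO3 (4 equiv), DMF/H2O, rt; aq. citric acid work-up
Reagents that add atoms: none
Why: 9-BBN adds its B–H bond syn and anti-Markovnikov to the monosubstituted C4'=C5' end of the diene to give the primary homoallylic borane 14; zerovalent palladium then inserts into the C3'–I bond of 13 with retention, the base-bound borate transfers the C4' alkyl group to divalent palladium, and reductive elimination forms the C3'–C4' bond. The closest known reaction type is the B-alkyl Suzuki–Miyaura coupling of homoallylic 9-BBN boranes, made from 4-methyl-1,3-dienes, with (E)-2-iodoalk-2-enes. No ring is closed and no stereocentre is formed; the E geometry of C2'=C3' is that of the alkenyl iodide and is kept because oxidative addition and reductive elimination are stereoretentive, while C6'=C7' and C10'=C11' are not touched. The step needs site selectivity in the hydroboration, which the bulk of 9-BBN secures by leaving the two trisubstituted alkenes and the benzoate alone, and chemoselectivity for the C(sp2)–I bond over the allylic benzoate, which the much faster oxidative addition of the iodide at room temperature secures. The acidic 4-OH is carried as its cesium salt by the extra Cs2CO3 and should stay a spectator, and the wide bite angle of dppf should favour reductive elimination over β-hydride elimination of the alkylpalladium intermediate.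

**Compound list**

1 | geranyl acetate, (2E)-3,7-dimethylocta-2,6-dien-1-yl acetate | CC(C)=CCC/C(C)=C/COC(C)=O | starting material
2 | (2E,6E)-8-hydroxy-3,7-dimethylocta-2,6-dien-1-yl acetate | CC(=O)OC/C=C(\C)CC/C=C(\C)CO | intermediate
3 | (2E,6E)-8-(acetyloxy)-2,6-dimethylocta-2,6-dien-1-yl benzoate | CC(=O)OC/C=C(\C)CC/C=C(\C)COC(=O)c1ccccc1 | intermediate
4 | (2E,6E)-8-hydroxy-2,6-dimethylocta-2,6-dien-1-yl benzoate | OC/C=C(\C)CC/C=C(\C)COC(=O)c1ccccc1 | intermediate
5 | (2E,6E)-2,6-dimethyl-8-oxoocta-2,6-dien-1-yl benzoate | O=C/C=C(\C)CC/C=C(\C)COC(=O)c1ccccc1 | intermediate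
6 | (2E,6E)-2,6-dimethylnona-2,6,8-trien-1-yl benzoate | C=C/C=C(\C)CC/C=C(\C)COC(=O)c1ccccc1 | intermediate
7 | hex-4-yn-1-ol | CC#CCCCO | starting material
8 | alkenylzirconocene: (4E)-5-[chlorobis(cyclopentadienyl)zirconio]hex-4-en-1-yl oxide bound to a second Cp2ZrCl unit | C/C(=C\CCCO[Zr](Cl)(C1C=CC=C1)C1C=CC=C1)[Zr](Cl)(C1C=CC=C1)C1C=CC=C1 | intermediate (not isolated)
9 | (4E)-5-iodohex-4-en-1-ol | I/C(C)=C/CCCO | intermediate
10 | (4E)-5-iodohex-4-enoic acid | I/C(C)=C/CCC(=O)O | intermediate
11 | methyl salicylate | COC(=O)c1ccccc1O | starting material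
12 | methyl 2-{[(4E)-5-iodohex-4-enoyl]oxy}benzoate | I/C(C)=C/CCC(=O)Oc1ccccc1C(=O)OC | intermediate
13 | 4-hydroxy-3-[(2E)-3-iodobut-2-en-1-yl]-2H-chromen-2-one | I/C(C)=C/Cc1c(O)c2ccccc2oc1=O | intermediate
14 | (2E,6E)-9-(9-borabicyclo[3.3.1]nonan-9-yl)-2,6-dimethylnona-2,6-dien-1-yl benzoate | C/C(=C\CCB1C2CCCC1CCC2)CC/C=C(\C)COC(=O)c1ccccc1 | intermediate (not isolated)
15 | E-omega-benzoyloxyferulenol, (2E,6E,10E)-12-(4-hydroxy-2-oxo-2H-chromen-3-yl)-2,6,10-trimethyldodeca-2,6,10-trien-1-yl benzoate | C/C(=C\CC/C(C)=C/Cc1c(O)c2ccccc2oc1=O)CC/C=C(\C)COC(=O)c1ccccc1 | target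

**Count and risks**

Total steps: 10. Longest linear sequence: 6 (steps 1–5, then step 10); the second branch has 5 (steps 6–9, then step 10).

Steps most likely to fail:

Step 10. Zerovalent palladium may ionise the allylic benzoate, and the soft coumarin-4-olate may then capture the π-allyl complex; the chelating olate may also stall transmetalation. Fallback: the order of chain union and ring formation is inverted, so that palladium never meets the coumarin-olate. Setting out from 6 and 10, borane 14 is made as before and coupled with the cesium salt of acid 10 (Pd(dppf)Cl2, AsPh3, Cs2CO3, DMF/H2O, rt). The only nucleophile present is then a carboxylate, which can do no more than return the same allylic ester. This should give (4E,8E,12E)-14-(benzoyloxy)-5,9,13-trimethyltetradeca-4,8,12-trienoic acid F1. Carbodiimide esterification with 11 should give 2-(methoxycarbonyl)phenyl (4E,8E,12E)-14-(benzoyloxy)-5,9,13-trimethyltetradeca-4,8,12-trienoate F2. LiN(SiMe3)2 in THF, then dilute HCl, should close the pyranone ring as in step 9, and the sequence comes back to the route at 15.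

Step 3. The methanolysis may fail to discriminate between the two primary allylic esters, so that the benzoate is lost alongside the acetate. Fallback: orthogonal silyl protection replaces the kinetic discrimination of two esters. Setting out from 2, silylation (TBSCl, imidazole, DMF) should give (2E,6E)-8-[(tert-butyldimethylsilyl)oxy]-3,7-dimethylocta-2,6-dien-1-yl acetate F3. Complete methanolysis (K2CO3, MeOH) should give (2E,6E)-8-[(tert-butyldimethylsilyl)oxy]-3,7-dimethylocta-2,6-dien-1-ol F4. MnO2 in CH2Cl2 should give (2E,6E)-8-[(tert-butyldimethylsilyl)oxy]-3,7-dimethylocta-2,6-dienal F5. HF·pyridine in THF should give (2E,6E)-8-hydroxy-3,7-dimethylocta-2,6-dienal F6, and benzoylation (BzCl, pyridine) comes back to the route at 5.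

Step 9. The aryl ester enolate may expel the salicylate phenoxide (ketene formation and acyl scrambling), or the amide base may dehydroiodinate the alkenyl iodide before the ring closes. Fallback: the C3–C4 bond is made intermolecularly and the ring is closed through the lactone bond O1–C2 instead. Setting out from 10, methylation (MeI, K2CO3, DMF) should give methyl (4E)-5-iodohex-4-enoate F7. Its lithium enolate (LiN(i-Pr)2, THF, −78 °C, two equivalents) is C-acylated with 2-(acetyloxy)benzoyl chloride to give methyl (4E)-2-[2-(acetyloxy)benzoyl]-5-iodohex-4-enoate F8. NaOMe in MeOH then removes the acetyl group, the freed phenoxide lactonises onto the methyl ester, and the sequence comes back to the route at 13.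

**Further compounds**

F1 | step 10 | (4E,8E,12E)-14-(benzoyloxy)-5,9,13-trimethyltetradeca-4,8,12-trienoic acid | C/C(=C\CC/C(C)=C/CCC(=O)O)CC/C=C(\C)COC(=O)c1ccccc1
F2 | step 10 | 2-(methoxycarbonyl)phenyl (4E,8E,12E)-14-(benzoyloxy)-5,9,13-trimethyltetradeca-4,8,12-trienoate | C/C(=C\CC/C(C)=C/CCC(=O)Oc1ccccc1C(=O)OC)CC/C=C(\C)COC(=O)c1ccccc1
F3 | step 3 | (2E,6E)-8-[(tert-butyldimethylsilyl)oxy]-3,7-dimethylocta-2,6-dien-1-yl acetate | CC(=O)OC/C=C(\C)CC/C=C(\C)CO[Si](C)(C)C(C)(C)C
F4 | step 3 | (2E,6E)-8-[(tert-butyldimethylsilyl)oxy]-3,7-dimethylocta-2,6-dien-1-ol | OC/C=C(\C)CC/C=C(\C)CO[Si](C)(C)C(C)(C)C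
F5 | step 3 | (2E,6E)-8-[(tert-butyldimethylsilyl)oxy]-3,7-dimethylocta-2,6-dienal | O=C/C=C(\C)CC/C=C(\C)CO[Si](C)(C)C(C)(C)C
F6 | step 3 | (2E,6E)-8-hydroxy-3,7-dimethylocta-2,6-dienal | O=C/C=C(\C)CC/C=C(\C)CO
F7 | step 9 | methyl (4E)-5-iodohex-4-enoate | I/C(C)=C/CCC(=O)OC
F8 | step 9 | methyl (4E)-2-[2-(acetyloxy)benzoyl]-5-iodohex-4-enoate (racemic at C2) | I/C(C)=C/CC(C(=O)OC)C(=O)c1ccccc1OC(C)=O
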